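**Plan**

1. Core numbering: seven-membered ring C1 (ester CH), C2, C3 (methyl carbinol), C4, C5 and C6 (ring fusion), C7 (isopropyl CH); five-membered ring C5–C10–C9(CH3)–C8–C6. Retrosynthetic cuts: the C1–O acyl bond, both epoxide C–O bonds, the C3–OH/C3–CH3 pair (back to a carbonyl), then C4–C5, C1–C2 (acetoacetate aldol), C9=C10 (metathesis), C5–C10 (vinyl addition) and C6–C7 (nitro-Michael).
2. Forward: a Michael addition joins C6–C7; vinyl addition and ring-closing metathesis give the cyclopentene; Nef reaction and acetoacetate aldol attach C1–C4; palladium-catalysed allylic alkylation closes the seven-membered ring at C4–C5; the C3 carbonyl is then moved to C1 with introduction of the C3 methyl, followed by reduction, directed epoxidation/hydride opening, acylation and directed ring epoxidation.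
3. Enabling feature: C5 is allylic to the C9=C10 alkene of the five-membered ring (the later epoxide) and C4 is α to the C3 carbonyl of the seven-membered ring (the later carbinol), so the C4–C5 bond beside the ring fusion can be made from a β-keto ester enolate and a cyclopentenyl π-allyl palladium unit.
4. Stereochemistry: C6 and C7 come from the chiral amine catalyst; C5 from Felkin–Anh vinyl addition, Mitsunobu inversion and net retention at palladium (trans fusion); C1 from hydride addition to the cyclic ketone anti to isopropyl; C3 from C1–OH-directed epoxidation; C9/C10 from C3–OH-directed epoxidation.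

Key step: step 11

Remark (assumption): 1 and 3 are taken as purchasable.
Remark: the aldol of step 9 is not expected to control C1, because the aldehyde α-carbon carries two secondary groups of similar size. Compounds 14–17 are therefore carried as C1-epimer mixtures on purpose; the centre is erased in step 12 and set in step 15. Compound 16 is drawn with the C4 ester trans to C10; that centre equilibrates through the enol.

**Route**

Step 1
Reactants: 1 ethyl 4-methylpent-4-enoate
Product: 2 4-methylpent-4-enal
Conditions: (i-Bu)2AlH (1.05 equiv), CH2Cl2, −78 °C; aq. KNaC4H4O6 work-up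
Reagents that add atoms: none
Why: Partial ester reduction with (i-Bu)2AlH at low temperature stops at the aluminium hemiacetal, which gives the aldehyde on work-up; no stereocentre is formed.

Step 2
Reactants: 2 4-methylpent-4-enal; 3 (E)-3-methyl-1-nitrobut-1-ene
Product: 4 (2S,3S)-4-methyl-2-(2-methylprop-2-en-1-yl)-3-(nitromethyl)pentanal
Conditions: (R)-α,α-diphenylprolinol trimethylsilyl ether (10 mol%), 4-nitrophenol (10 mol%), toluene, 0 °C → rt
Reagents that add atoms: none
Why: Enamine-catalysed Michael addition of an aldehyde to a nitroalkene, in which the (E)-enamine of 2, shielded on one face by the diphenyl(silyloxy)methyl group of the (R)-catalyst, adds to 3 through a synclinal transition state and sets the syn pair C6 (S) and C7 (S) together.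

Step 3
Reactants: 4 (2S,3S)-4-methyl-2-(2-methylprop-2-en-1-yl)-3-(nitromethyl)pentanal
Product: 5 (3S,4S)-6-methyl-4-[(2S)-3-methyl-1-nitrobutan-2-yl]hepta-1,6-dien-3-ol
Conditions: CH2=CHMgBr (1.2 equiv), THF, −78 °C; then H2O at −78 °C
Reagents that add atoms: vinylmagnesium bromide, C=C[Mg]Br
Why: Grignard 1,2-addition to the aldehyde should outrun deprotonation of the kinetically slow nitroalkane at −78 °C, and Felkin–Anh attack anti to the branched C7 substituent should favour the (3S) carbinol, while any (3R) epimer is converted by step 4 into the on-route alcohol 8.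

Step 4
Reactants: 5 (3S,4S)-6-methyl-4-[(2S)-3-methyl-1-nitrobutan-2-yl]hepta-1,6-dien-3-ol
Product: 6 (1R,5S)-3-methyl-5-[(2S)-3-methyl-1-nitrobutan-2-yl]cyclopent-2-en-1-ol
Conditions: RuCl2(=CHPh)(PCy3)(H2IMes) (second-generation Grubbs catalyst, 3 mol%), CH2Cl2, 40 °C
Reagents that add atoms: none
Why: Ring-closing metathesis of the 1,6-diene closes the cyclopentene with loss of ethylene and forms the trisubstituted C9=C10 alkene without touching a stereocentre; the cis alcohol 6 is separated here from any trans isomer 8.

Step 5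
Reactants: 6 (1R,5S)-3-methyl-5-[(2S)-3-methyl-1-nitrobutan-2-yl]cyclopent-2-en-1-ol
Product: 7 (1S,5S)-3-methyl-5-[(2S)-3-methyl-1-nitrobutan-2-yl]cyclopent-2-en-1-yl 4-nitrobenzoate
Conditions: 4-nitrobenzoic acid, PPh3, DIAD, toluene, −20 → 0 °C
Reagents that add atoms: 4-nitrobenzoic acid, OC(=O)c1ccc(cc1)[N+](=O)[O-]
Why: Mitsunobu esterification, in which the oxyphosphonium salt of the cis allylic alcohol is displaced by the carboxylate in an SN2 reaction from the face anti to the side chain, inverting C5 to the trans configuration.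

Step 6
Reactants: 7 (1S,5S)-3-methyl-5-[(2S)-3-methyl-1-nitrobutan-2-yl]cyclopent-2-en-1-yl 4-nitrobenzoate
Product: 8 (1S,5S)-3-methyl-5-[(2S)-3-methyl-1-nitrobutan-2-yl]cyclopent-2-en-1-ol
Conditions: K2CO3 (0.2 equiv), MeOH, 0 °C
Reagents that add atoms: none
Why: Base-catalysed transesterification of the activated aryl ester proceeds by acyl–oxygen cleavage, so the inverted C5 centre is kept.

Step 7
Reactants: 8 (1S,5S)-3-methyl-5-[(2S)-3-methyl-1-nitrobutan-2-yl]cyclopent-2-en-1-ol
Product: 10 (2S)-2-[(1S,2S)-2-hydroxy-4-methylcyclopent-3-en-1-yl]-3-methylbutanal, via potassium nitronate 9 (not isolated)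
Conditions: t-BuOK (1.1 equiv), THF, 0 °C; then added to TiCl3, NH4OAc, H2O–THF, 0 °C → rt
Reagents that add atoms: water, O
Why: Reductive Nef reaction, in which the nitronate is reduced by buffered aqueous TiCl3 to the imine and hydrolysed to the aldehyde under near-neutral conditions, so the α-centre C7 and the allylic alcohol should survive, and the trans 1,2-arrangement prevents lactol formation.

Step 8
Reactants: 10 (2S)-2-[(1S,2S)-2-hydroxy-4-methylcyclopent-3-en-1-yl]-3-methylbutanal
Product: 11 methyl (1S,5S)-3-methyl-5-[(2S)-3-methyl-1-oxobutan-2-yl]cyclopent-2-en-1-yl carbonate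
Conditions: ClCO2CH3, pyridine, CH2Cl2, 0 °C
Reagents that add atoms: methyl chloroformate, COC(=O)Cl
Why: O-acylation of the secondary allylic alcohol with a chloroformate gives the mixed carbonate with retention at C5, the hindered aldehyde being inert to pyridine at 0 °C.

Step 9
Reactants: 11 methyl (1S,5S)-3-methyl-5-[(2S)-3-methyl-1-oxobutan-2-yl]cyclopent-2-en-1-yl carbonate; 12 methyl acetoacetate
Product: 14 methyl (6S)-5-hydroxy-6-[(1S,2S)-2-[(methoxycarbonyl)oxy]-4-methylcyclopent-3-en-1-yl]-7-methyl-3-oxooctanoate (epimers at the carbinol carbon; core C1), via acetoacetate dianion 13 (not isolated)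
Conditions: 12, NaH, THF, 0 °C; n-BuLi, 0 °C; then 11, −78 °C; AcOH quench at −78 °C
Reagents that add atoms: none
Why: Aldol addition of the acetoacetate dianion through its terminal carbon forms C1–C2 and gives the δ-hydroxy β-keto ester, the carbonate being too poor an electrophile to compete at −78 °C; the new C1 centre is formed without control and is not needed.

Step 10
Reactants: 14 methyl (6S)-5-hydroxy-6-[(1S,2S)-2-[(methoxycarbonyl)oxy]-4-methylcyclopent-3-en-1-yl]-7-methyl-3-oxooctanoate
Product: 15 methyl (6S)-5-[(tert-butyldimethylsilyl)oxy]-6-[(1S,2S)-2-[(methoxycarbonyl)oxy]-4-methylcyclopent-3-en-1-yl]-7-methyl-3-oxooctanoate (core C1 epimers)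
Conditions: TBSOTf, 2,6-lutidine, CH2Cl2, −78 °C; aq. citric acid work-up
Reagents that add atoms: tert-butyldimethylsilyl trifluoromethanesulfonate, CC(C)(C)[Si](C)(C)OS(=O)(=O)C(F)(F)F
Why: Silyl ether formation at the hindered secondary alcohol with a silyl triflate and a hindered base blocks lactonisation and O-allylation in the next step and changes no stereocentre.

Step 11
Reactants: 15 methyl (6S)-5-[(tert-butyldimethylsilyl)oxy]-6-[(1S,2S)-2-[(methoxycarbonyl)oxy]-4-methylcyclopent-3-en-1-yl]-7-methyl-3-oxooctanoate
Product: 16 bicyclic β-keto ester (core: C1–OTBS; C3 ketone; C4–CO2CH3; C9=C10; 4S,5S,6R,7S; C1 epimers)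
Conditions: Pd(PPh3)4 (5 mol%), THF (0.01 M), 60 °C
Reagents that add atoms: none
Why: Zerovalent palladium binds the alkene face anti to the carbonate and ionises it with inversion, giving a π-allyl complex over C5–C10–C9 with the metal syn to the C6 side chain, while the methoxide released with CO2 deprotonates the β-keto ester at C4. The soft enolate carbon then attacks C5 from the face opposite the metal, which is an intramolecular Tsuji–Trost allylic alkylation of a β-keto ester by an allylic carbonate. The seven-membered ring closes in the exo mode at the allyl terminus (7-exo with respect to the allyl unit), leaving the C9=C10 alkene outside the new ring. C5 is set by this double inversion (net retention), so the trans carbonate made in steps 5–8 gives the trans ring fusion, whereas C4 is an epimerisable centre that is removed in step 12. The step needs attack at C5 and not at the tertiary C9 (which would give a strained bridged ring), C- and not O-alkylation, and cyclisation faster than β-hydride loss to a cyclopentadiene; the tether length, the soft doubly stabilised nucleophile, and the neutral dilute conditions should secure these.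

Step 12
Reactants: 16 bicyclic β-keto ester
Product: 18 dienone (core: C3 ketone; C1=C2; C9=C10; 5S,6R,7R), via silyloxy ketone 17 (not isolated)
Conditions: LiCl, H2O, DMSO, 140 °C; cool to rt, then DBU
Reagents that add atoms: none
Why: Krapcho dealkoxycarbonylation removes the C4 ester and E1cB elimination of the β-silyloxy group through the C2 enolate then gives the cis enone, erasing both labile centres (C4 and C1); the hindered γ-hydrogen at C7 should not exchange with DBU at room temperature.

Step 13
Reactants: 18 dienone (C3 ketone)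
Product: 19 tertiary allylic alcohol (core: C3(OH)CH3; C1=C2; C9=C10; 5S,6R,7R; C3 epimers)
Conditions: CH3Li, THF, −78 °C; then H2O
Reagents that add atoms: methyllithium, [Li]C
Why: Organolithium 1,2-addition to the enone carbonyl brings in the C3 methyl group; the C3 configuration does not matter because this carbon becomes sp2 again in step 14.

Step 14
Reactants: 19 tertiary allylic alcohol
Product: 20 transposed dienone (core: C1 ketone; C2=C3(CH3); C9=C10; 5S,6R,7S)
Conditions: pyridinium chlorochromate (C5H5NH)[CrO3Cl], 4 Å molecular sieves, CH2Cl2, rt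
Reagents that add atoms: pyridinium chlorochromate, [O-][Cr](=O)(=O)Cl.c1cc[nH+]cc1
Why: Dauben–Babler oxidative transposition, in which the tertiary allylic chromate ester undergoes a [3,3] shift that places a chromium-bound oxygen on C1 and is then oxidised to the C1 ketone conjugated with C2=C3.

Step 15
Reactants: 20 transposed dienone (C1 ketone)
Product: 21 allylic alcohol (core: C1–OH cis to the C7 isopropyl; C2=C3; C9=C10; 1S,5S,6R,7S)
Conditions: LiBH(s-Bu)3, THF, −78 °C; then H2O
Reagents that add atoms: none
Why: 1,2-Reduction of a β,β-disubstituted enone by a bulky trialkylborohydride, whose hydride should approach the carbonyl from the face anti to the adjacent C7 isopropyl group (as with 2-alkylcycloalkanones), setting C1 with the hydroxyl cis to isopropyl.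

Step 16
Reactants: 21 allylic alcohol
Product: 22 epoxy alcohol (core: C2–C3 epoxide cis to C1–OH; C9=C10; 1S,2S,3R,5S,6R,7S)
Conditions: VO(acac)2 (2 mol%), t-BuOOH, CH2Cl2, 0 °C → rt
Reagents that add atoms: tert-butyl hydroperoxide, CC(C)(C)OO
Why: Vanadium-catalysed hydroxyl-directed epoxidation of a cyclic allylic alcohol delivers oxygen to the C2=C3 face syn to the C1 hydroxyl, setting C3 (and C2), and leaves the undirected C9=C10 alkene untouched.

Step 17
Reactants: 22 epoxy alcohol
Product: 23 diol (core: C1–OH and C3(OH)CH3 cis; C9=C10; 1R,3R,5S,6R,7S)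
Conditions: LiAlH4, THF, 0 → 50 °C; then H2O, aq. NaOH
Reagents that add atoms: none
Why: Hydride reduction of the epoxide by SN2 attack at the secondary C2 and not at the tertiary C3 keeps the C3–O bond, so the tertiary carbinol configuration fixed in step 16 is carried into the cis-1,3-diol.

Step 18
Reactants: 24 isovanillic acid (3-hydroxy-4-methoxybenzoic acid)
Product: 26 3-[(tert-butyldimethylsilyl)oxy]-4-methoxybenzoic acid, via silyl ester silyl ether 25 (not isolated)
Conditions: TBSCl (2.5 equiv), imidazole, DMF, rt; then AcOH, THF–H2O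
Reagents that add atoms: tert-butyldimethylsilyl chloride, CC(C)(C)[Si](C)(C)Cl
Why: Double silylation followed by selective hydrolysis of the labile silyl ester leaves the aryl silyl ether and masks the phenol for the acylation.

Step 19
Reactants: 23 diol; 26 3-[(tert-butyldimethylsilyl)oxy]-4-methoxybenzoic acid
Product: 28 C1 ester of 23 with 26 (core: 1R,3R,5S,6R,7S), via mixed anhydride 27 (not isolated)
Conditions: 26, 2,4,6-trichlorobenzoyl chloride, Et3N, THF, rt; then 23, DMAP, toluene, 60 °C
Reagents that add atoms: none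
Why: Yamaguchi esterification, in which the mixed anhydride acylates under DMAP catalysis only the secondary C1 hydroxyl (the tertiary C3 hydroxyl is too hindered), with retention at C1.

Step 20
Reactants: 28 C1 ester
Product: 29 silyl-protected epoxide (core: C9–C10 epoxide on the face of the C3 hydroxyl; 1R,3R,5S,6R,7S,9R,10S)
Conditions: VO(acac)2 (5 mol%), t-BuOOH, CH2Cl2, 0 °C → rt
Reagents that add atoms: tert-butyl hydroperoxide, CC(C)(C)OO
Why: Vanadium-catalysed hydroxyl-directed epoxidation through the bishomoallylic tertiary C3 hydroxyl, which sits cis-1,3 to C10 across the seven-membered ring and should deliver oxygen to the C9=C10 face on its own side (syn to C4), setting C9 and C10; the product cannot cyclise because hydroxyl and epoxide oxygen share one face.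

Step 21
Reactants: 29 silyl-protected epoxide
Product: 30 CNP0106636.1
Conditions: Bu4NF, AcOH, THF, 0 °C
Reagents that add atoms: none
Why: Buffered fluoride cleavage of the aryl silyl ether frees the phenol without affecting the ester, the epoxide or the tertiary alcohol.

**Compound list**

1 | ethyl 4-methylpent-4-enoate | CCOC(=O)CCC(C)=C | starting material
2 | 4-methylpent-4-enal | O=CCCC(C)=C | intermediate
3 | (E)-3-methyl-1-nitrobut-1-ene | CC(C)/C=C/[N+](=O)[O-] | starting material
4 | (2S,3S)-4-methyl-2-(2-methylprop-2-en-1-yl)-3-(nitromethyl)pentanal | O=C[C@@H](CC(C)=C)[C@H](C(C)C)C[N+](=O)[O-] | intermediate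
5 | (3S,4S)-6-methyl-4-[(2S)-3-methyl-1-nitrobutan-2-yl]hepta-1,6-dien-3-ol | C=C[C@H](O)[C@@H](CC(C)=C)[C@H](C(C)C)C[N+](=O)[O-] | intermediate
6 | (1R,5S)-3-methyl-5-[(2S)-3-methyl-1-nitrobutan-2-yl]cyclopent-2-en-1-ol | CC(C)[C@H](C[N+](=O)[O-])[C@@H]1CC(C)=C[C@@H]1O | intermediate
7 | (1S,5S)-3-methyl-5-[(2S)-3-methyl-1-nitrobutan-2-yl]cyclopent-2-en-1-yl 4-nitrobenzoate | CC(C)[C@H](C[N+](=O)[O-])[C@@H]1CC(C)=C[C@H]1OC(=O)c1ccc(cc1)[N+](=O)[O-] | intermediate
8 | (1S,5S)-3-methyl-5-[(2S)-3-methyl-1-nitrobutan-2-yl]cyclopent-2-en-1-ol | CC(C)[C@H](C[N+](=O)[O-])[C@@H]1CC(C)=C[C@H]1O | intermediate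
9 | potassium nitronate of 8 | CC(C)[C@H](C=[N+]([O-])[O-])[C@@H]1CC(C)=C[C@H]1O.[K+] | intermediate (not isolated)
10 | (2S)-2-[(1S,2S)-2-hydroxy-4-methylcyclopent-3-en-1-yl]-3-methylbutanal | CC(C)[C@H](C=O)[C@@H]1CC(C)=C[C@H]1O | intermediate
11 | methyl (1S,5S)-3-methyl-5-[(2S)-3-methyl-1-oxobutan-2-yl]cyclopent-2-en-1-yl carbonate | CC(C)[C@H](C=O)[C@@H]1CC(C)=C[C@H]1OC(=O)OC | intermediate
12 | methyl acetoacetate (methyl 3-oxobutanoate) | COC(=O)CC(C)=O | starting material
13 | sodium lithium dianion of methyl acetoacetate | COC(=O)[CH-]C(=O)[CH2-].[Na+].[Li+] | intermediate (not isolated)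
14 | methyl (6S)-5-hydroxy-6-[(1S,2S)-2-[(methoxycarbonyl)oxy]-4-methylcyclopent-3-en-1-yl]-7-methyl-3-oxooctanoate, mixture of epimers at the carbinol carbon (core C1) | COC(=O)CC(=O)CC(O)[C@@H](C(C)C)[C@@H]1CC(C)=C[C@H]1OC(=O)OC | intermediate
15 | methyl (6S)-5-[(tert-butyldimethylsilyl)oxy]-6-[(1S,2S)-2-[(methoxycarbonyl)oxy]-4-methylcyclopent-3-en-1-yl]-7-methyl-3-oxooctanoate, core C1 epimers | COC(=O)CC(=O)CC(O[Si](C)(C)C(C)(C)C)[C@@H](C(C)C)[C@@H]1CC(C)=C[C@H]1OC(=O)OC | intermediate
16 | trans-fused bicyclic β-keto ester, core numbering: C1–OTBS (epimers), C3 ketone, C4–CO2CH3 (trans to C10), C7 isopropyl, C9 methyl, C9=C10; (4S,5S,6R,7S) | CC(C)(C)[Si](C)(C)OC1CC(=O)[C@@H](C(=O)OC)[C@H]2[C@@H](CC(C)=C2)[C@@H]1C(C)C | intermediate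
17 | bicyclic ketone, core numbering: C1–OTBS (epimers), C3 ketone, C9=C10; (5S,6R,7S) | CC(C)(C)[Si](C)(C)OC1CC(=O)C[C@H]2[C@@H](CC(C)=C2)[C@@H]1C(C)C | intermediate (not isolated)
18 | bicyclic dienone, core numbering: C3 ketone, C1=C2, C9=C10; (5S,6R,7R) | C1=CC(=O)C[C@H]2[C@@H](CC(C)=C2)[C@@H]1C(C)C | intermediate
19 | tertiary allylic alcohol, core numbering: C3(OH)CH3 (epimers), C1=C2, C9=C10; (5S,6R,7R) | C1=CC(C)(O)C[C@H]2[C@@H](CC(C)=C2)[C@@H]1C(C)C | intermediate
20 | transposed dienone, core numbering: C1 ketone, C2=C3(CH3), C9=C10; (5S,6R,7S) | O=C1C=C(C)C[C@H]2[C@@H](CC(C)=C2)[C@@H]1C(C)C | intermediate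
21 | allylic alcohol, core numbering: C1–OH cis to C7 isopropyl, C2=C3(CH3), C9=C10; (1S,5S,6R,7S) | O[C@@H]1C=C(C)C[C@H]2[C@@H](CC(C)=C2)[C@@H]1C(C)C | intermediate
22 | epoxy alcohol, core numbering: C2–C3 epoxide cis to C1–OH, C9=C10; (1S,2S,3R,5S,6R,7S) | O[C@@H]1[C@@H]2O[C@]2(C)C[C@H]3[C@@H](CC(C)=C3)[C@@H]1C(C)C | intermediate
23 | diol, core numbering: C1–OH and C3(OH)CH3 cis, C9=C10; (1R,3R,5S,6R,7S) | O[C@@H]1C[C@](C)(O)C[C@H]2[C@@H](CC(C)=C2)[C@@H]1C(C)C | intermediate
24 | isovanillic acid (3-hydroxy-4-methoxybenzoic acid) | COc1ccc(C(=O)O)cc1O | starting material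
25 | tert-butyldimethylsilyl 3-[(tert-butyldimethylsilyl)oxy]-4-methoxybenzoate | COc1ccc(cc1O[Si](C)(C)C(C)(C)C)C(=O)O[Si](C)(C)C(C)(C)C | intermediate (not isolated)
26 | 3-[(tert-butyldimethylsilyl)oxy]-4-methoxybenzoic acid | COc1ccc(cc1O[Si](C)(C)C(C)(C)C)C(=O)O | intermediate
27 | 3-[(tert-butyldimethylsilyl)oxy]-4-methoxybenzoic 2,4,6-trichlorobenzoic anhydride | COc1ccc(cc1O[Si](C)(C)C(C)(C)C)C(=O)OC(=O)c1c(Cl)cc(Cl)cc1Cl | intermediate (not isolated)
28 | C1 3-[(tert-butyldimethylsilyl)oxy]-4-methoxybenzoate of diol 23; (1R,3R,5S,6R,7S) | COc1ccc(C(=O)O[C@@H]2C[C@](C)(O)C[C@H]3[C@@H](CC(C)=C3)[C@@H]2C(C)C)cc1O[Si](C)(C)C(C)(C)C | intermediate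
29 | C9–C10 epoxide of 28 (epoxide on the face of the C3 hydroxyl); (1R,3R,5S,6R,7S,9R,10S) | COc1ccc(C(=O)O[C@@H]2C[C@](C)(O)C[C@H]3[C@@H](C[C@@]4(C)O[C@@H]34)[C@@H]2C(C)C)cc1O[Si](C)(C)C(C)(C)C | intermediate
30 | CNP0106636.1, the C1 isovanillate of the epoxy diol; (1R,3R,5S,6R,7S,9R,10S) | COc1ccc(C(=O)O[C@@H]2C[C@](C)(O)C[C@H]3[C@@H](C[C@@]4(C)O[C@@H]34)[C@@H]2C(C)C)cc1O | target

**Step count and risks**

Total: 21 steps. Longest linear sequence: 20 steps (steps 1–17 and 19–21; step 18 is a one-step side branch).

Step 11 (key ring closure). The seven-membered ring may close too slowly, so that the π-allyl intermediate loses a β-hydrogen to give a cyclopentadiene, reacts between molecules, or loses its trans relationship through metal exchange at the allyl unit. Fallback, setting out from 11: the C4–C5 bond would be made between two molecules by the same palladium chemistry, and the ring would be closed at C1=C2. Alkylation of carbonate 11 with methyl 4-(dimethoxyphosphoryl)-3-oxobutanoate (Pd(PPh3)4, THF) at its doubly activated carbon should give, again with net retention, the trans phosphonate keto ester aldehyde F1. Treatment with NaH (2 equiv) in dilute THF should then close the ring by intramolecular Horner–Wadsworth–Emmons olefination to the bicyclic enone ester F2. Dealkoxycarbonylation with LiCl in wet DMSO rejoins the route at 18.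

Step 20 (ring epoxidation). The tertiary hydroxyl may bind vanadium poorly, so that oxygen is delivered from the sterically open face anti to C4 and the facial selectivity is lost. Fallback, setting out from 23: the diol would be tied up with 1,1'-carbonyldiimidazole as the cyclic carbonate F3, which also keeps the C3 oxygen from attacking a bromonium ion. N-Bromosuccinimide in aqueous acetone should then form the bromonium ion on the open face and add water at the tertiary C9 from the opposite face, giving the bromohydrin F4. K2CO3 in methanol would close the epoxide with inversion at C10 and cleave the carbonate, giving the epoxy diol F5 with oxygen on the required face. Acylation of the C1 hydroxyl of F5 with 26 under the conditions of step 19 returns to the route at 29.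

Step 5 (Mitsunobu inversion). The activated allylic alcohol may ionise to an allyl cation with a tertiary terminus, leading to loss of stereospecificity, allylic transposition or elimination. Fallback, setting out from 5: the inversion would be moved to the open-chain stage and done by oxidation and reduction. Dess–Martin oxidation of 5 should give the vinyl ketone F6. Its 1,2-reduction with NaBH4/CeCl3 in methanol at −78 °C under Felkin–Anh control (hydride anti to the C7 branch) should give the (3R)-dienol F7. Ring-closing metathesis of F7 under the conditions of step 4 returns to the route at 8 directly.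

Further compounds

F1 | step 11 | methyl 4-(dimethoxyphosphoryl)-2-[(1S,5R)-3-methyl-5-[(2S)-3-methyl-1-oxobutan-2-yl]cyclopent-2-en-1-yl]-3-oxobutanoate (epimers at C2 of the butanoate) | CC(C)[C@H](C=O)[C@@H]1CC(C)=C[C@H]1C(C(=O)OC)C(=O)CP(=O)(OC)OC
F2 | step 11 | bicyclic enone ester, core numbering: C3 ketone, C4–CO2CH3 (epimers), C1=C2, C9=C10; (5S,6S,7R) | C1=CC(=O)C(C(=O)OC)[C@H]2[C@@H](CC(C)=C2)[C@@H]1C(C)C
F3 | step 20 | cyclic carbonate of diol 23 (C1–O–CO–O–C3) | O=C1O[C@@H]2C[C@](C)(O1)C[C@H]3[C@@H](CC(C)=C3)[C@@H]2C(C)C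
F4 | step 20 | bromohydrin of F3, core numbering: C9–OH on the face of the C3 oxygen, C10–Br on the opposite face | O=C1O[C@@H]2C[C@](C)(O1)C[C@H]3[C@@H](C[C@@](C)(O)[C@@H]3Br)[C@@H]2C(C)C
F5 | step 20 | epoxy diol, core numbering: C1–OH, C3(OH)CH3, C9–C10 epoxide; (1R,3R,5S,6R,7S,9R,10S) | O[C@@H]1C[C@](C)(O)C[C@H]2[C@@H](C[C@@]3(C)O[C@@H]23)[C@@H]1C(C)C
F6 | step 5 | (4S)-6-methyl-4-[(2S)-3-methyl-1-nitrobutan-2-yl]hepta-1,6-dien-3-one | C=CC(=O)[C@@H](CC(C)=C)[C@H](C(C)C)C[N+](=O)[O-]
F7 | step 5 | (3R,4S)-6-methyl-4-[(2S)-3-methyl-1-nitrobutan-2-yl]hepta-1,6-dien-3-ol | C=C[C@@H](O)[C@@H](CC(C)=C)[C@H](C(C)C)C[N+](=O)[O-]
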